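**Plan**
- Retrosynthesis: cut the two O–S bonds, then C11=C12 and C11'=C12' (double Wittig, C15 + C10 + C15). In each ring the 3-hydroxyl is traced to a C3 ketone, the C4–O bond to an axial C4 bromide, and the C4–C5 bond to a one-carbon ring enlargement.
- Enabling feature: ring atoms C3, C5, C6, C1 and C2 form a cyclopentanone (C3 carbonyl) whose more substituted α-carbon C5 can shift onto a carbenoid carbon that becomes C4. The shift leaves the enolate O–C3=C4, so the vicinal C3/C4 dioxygenation is fixed as the ring grows.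
- Forward: dienylzirconium conjugate addition to 4,4-dimethylcyclopentenone and enolate methylation give the cyclopentanone carrying the whole C7–C11 chain. Dibromomethyllithium addition and carbenoid ring enlargement with bromination give the cyclohexanone. Acetate inversion, hydride reduction, Wittig salt formation, coupling to the C10 dialdehyde and sulfation follow.
- Stereochemistry: C6 from the chiral copper catalyst; C5 by trans alkylation, retained in the 1,2-shift; C4 by axial bromination then SN2 inversion; C3 by equatorial hydride delivery enforced by the syn-axial C1 methyl. Polyene geometry comes from the (E)-enynol, syn-hydrozirconation and thermal equilibration.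
- Sulfation is directed to the equatorial O4 by the stannylene acetal of each cis-diol.

Key step: step 5

Remark: carotenoid locants are used throughout (C1 = CMe2, C2 = CH2, C3 and C4 = oxygenated carbons, C5 = CHMe, C6 = chain-bearing carbon, chain C7 onward), and "TBSO-dienyl" means the (1E,3E)-5-(tert-butyldimethylsilyloxy)-3-methylpenta-1,3-dien-1-yl group. Compounds 1, 3 and 15 are taken as commercial. The target is drawn as the free bis(hydrogen sulfate), so step 10 ends with a cold cation exchange.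

**Step 1**
Reactants: 1 (2E)-3-methylpent-2-en-4-yn-1-ol
Product: 2 tert-butyldimethyl{[(2E)-3-methylpent-2-en-4-yn-1-yl]oxy}silane
Conditions: TBSCl, imidazole, DMF, 0 °C to rt
Reagents that add atoms: tert-butyldimethylsilyl chloride, CC(C)(C)[Si](C)(C)Cl
Why: Standard silylation of a primary allylic alcohol, which protects the hydroxyl against Cp2Zr(H)Cl and the organolithium steps; no stereocentre is formed.

**Step 2**
Reactants: 2 tert-butyldimethyl{[(2E)-3-methylpent-2-en-4-yn-1-yl]oxy}silane; 3 4,4-dimethylcyclopent-2-en-1-one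
Product: 5 {[(3R)-3-(TBSO-dienyl)-4,4-dimethylcyclopent-1-en-1-yl]oxy}trimethylsilane, via dienylzirconocene chloride 4 (not isolated)
Conditions: Cp2Zr(H)Cl, CH2Cl2, rt; then 3, CuCl (10 mol %), AgNTf2 (11 mol %), phosphoramidite from (S)-BINOL and bis[(R)-1-phenylethyl]amine (11 mol %), Me3SiCl, Et2O, rt; non-aqueous work-up (Florisil, pentane)
Reagents that add atoms: chlorotrimethylsilane, C[Si](C)(C)Cl
Why: syn-Hydrozirconation of the terminal alkyne gives the (1E,3E)-dienylzirconium, which undergoes copper-catalysed asymmetric conjugate addition (alkenylzirconocene/phosphoramidite type); the ligand selects the enone face and sets C6 (the ligand antipode named is the one expected to attack the same face as in its dialkylzinc additions to cyclic enones), and Me3SiCl traps the enolate regiospecifically toward the future C5.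

**Step 3**
Reactants: 5 {[(3R)-3-(TBSO-dienyl)-4,4-dimethylcyclopent-1-en-1-yl]oxy}trimethylsilane
Product: 7 (2R,3R)-3-(TBSO-dienyl)-2,4,4-trimethylcyclopentan-1-one, via lithium cyclopentenolate 6 (not isolated)
Conditions: MeLi, THF, 0 °C; then MeI, DMPU, −78 to −20 °C
Reagents that add atoms: iodomethane, CI
Why: MeLi cleaves the O–Si bond to the regiodefined lithium enolate, which is C-methylated anti to the neighbouring dienyl group, so the C5 methyl is trans to the C6 chain (also the thermodynamic epimer).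

**Step 4**
Reactants: 7 (2R,3R)-3-(TBSO-dienyl)-2,4,4-trimethylcyclopentan-1-one
Product: 8 (2R,3R)-1-(dibromomethyl)-3-(TBSO-dienyl)-2,4,4-trimethylcyclopentan-1-ol (both C1 epimers)
Conditions: CH2Br2, LiTMP, THF, −78 °C; aq NH4Cl
Reagents that add atoms: dibromomethane, BrCBr
Why: 1,2-Addition of dibromomethyllithium, made in situ by deprotonation of CH2Br2, to the cyclopentanone; the new carbinol centre becomes trigonal in the next step, so its configuration does not matter.

**Step 5**
Reactants: 8 (2R,3R)-1-(dibromomethyl)-3-(TBSO-dienyl)-2,4,4-trimethylcyclopentan-1-ol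
Product: 11 (2R,3R,4R)-2-bromo-4-(TBSO-dienyl)-3,5,5-trimethylcyclohexan-1-one, via lithium bromocarbenoid 9 (not isolated), via ring-enlarged lithium enolate 10 (not isolated)
Conditions: n-BuLi (2.2 equiv), THF, −78 to 0 °C; recool to −78 °C, NBS
Reagents that add atoms: N-bromosuccinimide, O=C1CCC(=O)N1Br
Why: Bromine–lithium exchange on the alkoxide of 8 gives the β-oxido carbenoid 9, in which the ring bond C3–C5 shifts to the carbenoid carbon C4 as bromide leaves (the closest known type is the β-oxido carbenoid one-carbon ring enlargement of ketones via dibromomethyllithium adducts), so the cyclopentane becomes the cyclohexane C1–C6 and the regiodefined enolate 10 (O–C3=C4) results. No ring is closed by cyclisation: the six-membered ring arises by a 1,2-alkyl shift within the five-membered ring, C5 migrating with retention so that the C5/C6 trans relation is carried over. The selectivity needed is migration of C5 and not of C2; it should be secured by the higher migratory aptitude of the more substituted α-carbon, the trend known for 2-alkylcycloalkanones in this reaction. NBS then brominates 10 at C4, its only nucleophilic carbon, by axial attack on the half-chair (anti to the pseudoaxial C5–H, on the face away from the axial C1 methyl), which sets C4 with bromine axial and cis to the C5 methyl. The step thus inserts C4 between C3 and C5, fixes the C3 carbonyl that later directs hydride to the axial 3-hydroxyl, and leaves at C4 a leaving group with the configuration needed for inversion to the equatorial oxygen.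

**Step 6**
Reactants: 11 (2R,3R,4R)-2-bromo-4-(TBSO-dienyl)-3,5,5-trimethylcyclohexan-1-one
Product: 12 (1S,2R,3R)-3-(TBSO-dienyl)-2,4,4-trimethyl-6-oxocyclohexyl acetate
Conditions: n-Bu4NOAc, acetone, 0 °C to rt
Reagents that add atoms: tetrabutylammonium acetate, CC(=O)[O-].CCCC[N+](CCCC)(CCCC)CCCC
Why: SN2 displacement of the axial, carbonyl-activated bromide by carboxylate with inversion places the C4 oxygen equatorial and trans to the C5 methyl, which is also the preferred epimer of an α-acetoxy cyclohexanone, so kinetic and equilibrium control should converge on 12.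

**Step 7**
Reactants: 12 (1S,2R,3R)-3-(TBSO-dienyl)-2,4,4-trimethyl-6-oxocyclohexyl acetate
Product: 13 (1R,2S,3R,4R)-4-(TBSO-dienyl)-3,5,5-trimethylcyclohexane-1,2-diol
Conditions: LiBH(s-Bu)3, THF, −78 °C; then NaOH, H2O2, H2O, 0 °C to rt
Reagents that add atoms: none
Why: Bulky-hydride reduction of a cyclohexanone in which axial attack at C3 is blocked by the syn-axial C1 methyl (3,3,5-trimethylcyclohexanone model), so hydride enters equatorially and gives the axial 3-hydroxyl cis to O4; the alkaline peroxide work-up oxidises the borane and saponifies the acetate.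

**Step 8**
Reactants: 13 (1R,2S,3R,4R)-4-(TBSO-dienyl)-3,5,5-trimethylcyclohexane-1,2-diol
Product: 14 [(2E,4E)-5-[(1R,4R,5S,6R)-4,5-dihydroxy-2,2,6-trimethylcyclohexyl]-3-methylpenta-2,4-dien-1-yl]triphenylphosphonium bromide
Conditions: Ph3P·HBr, MeOH, rt; crystallisation
Reagents that add atoms: triphenylphosphine hydrobromide, Br.c1ccc(cc1)P(c1ccccc1)c1ccccc1
Why: Acid methanolysis of the allylic silyl ether and ionisation to the pentadienyl cation, which PPh3 captures at the unhindered terminus C11 (standard C15 Wittig-salt preparation); the ring stereocentres are not involved.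

**Step 9**
Reactants: 14 [(2E,4E)-5-[(1R,4R,5S,6R)-4,5-dihydroxy-2,2,6-trimethylcyclohexyl]-3-methylpenta-2,4-dien-1-yl]triphenylphosphonium bromide (2 equiv); 15 (2E,4E,6E)-2,7-dimethylocta-2,4,6-trienedial
Product: 16 (all-E)-(3R,4S,5R,6R,3'R,4'S,5'R,6'R)-5,6,5',6'-tetrahydro-β,β-carotene-3,4,3',4'-tetrol
Conditions: 1,2-epoxybutane, EtOH, reflux, argon, dark; then thermal E/Z equilibration (heptane, reflux) and crystallisation
Reagents that add atoms: none
Why: Double Wittig olefination (C15 + C10 + C15 carotenoid assembly) forms C11=C12 and C11'=C12' and tolerates the free hydroxyls; Z isomers should revert to the all-E polyene on heating.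

**Step 10**
Reactants: 16 (all-E)-(3R,4S,5R,6R,3'R,4'S,5'R,6'R)-5,6,5',6'-tetrahydro-β,β-carotene-3,4,3',4'-tetrol
Product: 18 (all-E)-(3R,4S,5R,6R,3'R,4'S,5'R,6'R)-5,6,5',6'-tetrahydro-β,β-carotene-3,4,3',4'-tetrol 4,4'-bis(hydrogen sulfate), via bis(dibutylstannylene) acetal 17 (not isolated)
Conditions: Bu2SnO, MeOH–toluene, reflux, argon, dark, then evaporation; SO3·NMe3, THF–DMF, rt; Dowex 50W (H+ form), MeOH–H2O, 0 °C
Reagents that add atoms: sulfur trioxide–trimethylamine complex, C[N+](C)(C)S(=O)(=O)[O-]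
Why: Dibutylstannylene acetals of cis-1,2-diols on six-membered rings are sulfated at the equatorial oxygen (known regioselective sulfation of stannylene acetals), here O4, the axial O3 being further shielded by the syn-axial C1 methyl; cold cation exchange then gives the hydrogen sulfate form without touching a stereocentre.

**Compound list**
1 | (2E)-3-methylpent-2-en-4-yn-1-ol | C#C/C(C)=C/CO | starting material
2 | tert-butyldimethyl{[(2E)-3-methylpent-2-en-4-yn-1-yl]oxy}silane | C#C/C(C)=C/CO[Si](C)(C)C(C)(C)C | intermediate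
3 | 4,4-dimethylcyclopent-2-en-1-one | O=C1C=CC(C)(C)C1 | starting material
4 | chlorobis(cyclopentadienyl)[(1E,3E)-5-(tert-butyldimethylsilyloxy)-3-methylpenta-1,3-dien-1-yl]zirconium | Cl[Zr](/C=C/C(C)=C/CO[Si](C)(C)C(C)(C)C)(C1C=CC=C1)C1C=CC=C1 | intermediate
5 | {[(3R)-3-[(1E,3E)-5-(tert-butyldimethylsilyloxy)-3-methylpenta-1,3-dien-1-yl]-4,4-dimethylcyclopent-1-en-1-yl]oxy}trimethylsilane | C[Si](C)(C)OC1=C[C@@H](/C=C/C(C)=C/CO[Si](C)(C)C(C)(C)C)C(C)(C)C1 | intermediate
6 | lithium (3R)-3-[(1E,3E)-5-(tert-butyldimethylsilyloxy)-3-methylpenta-1,3-dien-1-yl]-4,4-dimethylcyclopent-1-en-1-olate | [Li]OC1=C[C@@H](/C=C/C(C)=C/CO[Si](C)(C)C(C)(C)C)C(C)(C)C1 | intermediate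
7 | (2R,3R)-3-[(1E,3E)-5-(tert-butyldimethylsilyloxy)-3-methylpenta-1,3-dien-1-yl]-2,4,4-trimethylcyclopentan-1-one (2,3-trans) | O=C1[C@H](C)[C@@H](/C=C/C(C)=C/CO[Si](C)(C)C(C)(C)C)C(C)(C)C1 | intermediate
8 | (2R,3R)-1-(dibromomethyl)-3-[(1E,3E)-5-(tert-butyldimethylsilyloxy)-3-methylpenta-1,3-dien-1-yl]-2,4,4-trimethylcyclopentan-1-ol (C1 epimers) | OC1(C(Br)Br)[C@H](C)[C@@H](/C=C/C(C)=C/CO[Si](C)(C)C(C)(C)C)C(C)(C)C1 | intermediate
9 | lithium alkoxide of 8 lithiated at the bromomethyl carbon (β-oxido carbenoid) | [Li]OC1(C([Li])Br)[C@H](C)[C@@H](/C=C/C(C)=C/CO[Si](C)(C)C(C)(C)C)C(C)(C)C1 | intermediate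
10 | lithium (3R,4R)-4-[(1E,3E)-5-(tert-butyldimethylsilyloxy)-3-methylpenta-1,3-dien-1-yl]-3,5,5-trimethylcyclohex-1-en-1-olate | [Li]OC1=C[C@H](C)[C@@H](/C=C/C(C)=C/CO[Si](C)(C)C(C)(C)C)C(C)(C)C1 | intermediate
11 | (2R,3R,4R)-2-bromo-4-[(1E,3E)-5-(tert-butyldimethylsilyloxy)-3-methylpenta-1,3-dien-1-yl]-3,5,5-trimethylcyclohexan-1-one (Br axial, cis to 3-methyl) | CC(C)(C)[Si](C)(C)OC/C=C(C)/C=C/[C@@H]1[C@@H](C)[C@@H](Br)C(=O)CC1(C)C | intermediate
12 | (1S,2R,3R)-3-[(1E,3E)-5-(tert-butyldimethylsilyloxy)-3-methylpenta-1,3-dien-1-yl]-2,4,4-trimethyl-6-oxocyclohexyl acetate | CC(C)(C)[Si](C)(C)OC/C=C(C)/C=C/[C@@H]1[C@@H](C)[C@H](OC(C)=O)C(=O)CC1(C)C | intermediate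
13 | (1R,2S,3R,4R)-4-[(1E,3E)-5-(tert-butyldimethylsilyloxy)-3-methylpenta-1,3-dien-1-yl]-3,5,5-trimethylcyclohexane-1,2-diol | CC(C)(C)[Si](C)(C)OC/C=C(C)/C=C/[C@@H]1[C@@H](C)[C@H](O)[C@H](O)CC1(C)C | intermediate
14 | [(2E,4E)-5-[(1R,4R,5S,6R)-4,5-dihydroxy-2,2,6-trimethylcyclohexyl]-3-methylpenta-2,4-dien-1-yl]triphenylphosphonium bromide | [Br-].C(/C=C(C)/C=C/[C@@H]1[C@@H](C)[C@H](O)[C@H](O)CC1(C)C)[P+](c1ccccc1)(c1ccccc1)c1ccccc1 | intermediate
15 | (2E,4E,6E)-2,7-dimethylocta-2,4,6-trienedial | O=C/C(C)=C/C=C/C=C(C)/C=O | starting material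
16 | (all-E)-(3R,4S,5R,6R,3'R,4'S,5'R,6'R)-5,6,5',6'-tetrahydro-β,β-carotene-3,4,3',4'-tetrol | CC(/C=C/C=C(C)/C=C/[C@@H]1[C@@H](C)[C@H](O)[C@H](O)CC1(C)C)=C\C=C\C=C(C)\C=C\C=C(C)\C=C\[C@@H]1[C@@H](C)[C@H](O)[C@H](O)CC1(C)C | intermediate
17 | 3,4:3',4'-bis-O-(dibutylstannanediyl) derivative of 16 | CC(/C=C/C=C(C)/C=C/[C@@H]1[C@@H](C)[C@H](O[Sn]2(CCCC)CCCC)[C@H](O2)CC1(C)C)=C\C=C\C=C(C)\C=C\C=C(C)\C=C\[C@@H]1[C@@H](C)[C@H](O[Sn]2(CCCC)CCCC)[C@H](O2)CC1(C)C | intermediate
18 | (all-E)-(3R,4S,5R,6R,3'R,4'S,5'R,6'R)-5,6,5',6'-tetrahydro-β,β-carotene-3,4,3',4'-tetrol 4,4'-bis(hydrogen sulfate) | CC(/C=C/C=C(C)/C=C/[C@@H]1[C@@H](C)[C@H](OS(=O)(=O)O)[C@H](O)CC1(C)C)=C\C=C\C=C(C)\C=C\C=C(C)\C=C\[C@@H]1[C@@H](C)[C@H](OS(=O)(=O)O)[C@H](O)CC1(C)C | target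

Total step count: 10. Longest linear sequence: 10 steps (1 to 18); fragments 3 and 15 enter in steps 2 and 9.

**Steps most likely to fail**

Step 2. The conjugate addition may be slow at the β-carbon flanked by the quaternary centre, the facial selectivity may be low or reversed, and the silyl enol ether may hydrolyse before methylation. Fallback, from 2 and 3 back to 7: Cp2Zr(H)Cl-catalysed hydroboration of 2 with pinacolborane gives the (1E,3E)-dienyl pinacolboronate F1. Hayashi–Miyaura addition of F1 to 3 with [Rh(OH)((S)-binap)]2 in dioxane–water at 80–100 °C should give (3S)-3-(TBSO-dienyl)-4,4-dimethylcyclopentan-1-one F2, with the well-established facial sense of this catalyst. Kinetic deprotonation of F2 with LDA at −78 °C should avoid the neopentyl methylene next to the quaternary carbon, and methylation with MeI anti to the dienyl group would give 7; any regioisomer would be removed by chromatography.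

Step 6. Acetate may act as a base, causing β-elimination of HBr toward the C4–C5 enone or enolisation instead of substitution. Fallback, from 8 back to 12: the ring enlargement of step 5 is repeated, but enolate 10 is quenched with Me3SiCl to give the six-membered trimethylsilyl enol ether F3. Rubottom oxidation (mCPBA, NaHCO3, CH2Cl2, −20 °C, then mild desilylation) should deliver oxygen to the same face as bromine and give the axial (2R)-hydroxy ketone F4. Mitsunobu inversion with acetic acid (PPh3, DIAD) then gives 12, so the C4–O bond is made from an electrophilic oxygen and inverted at the alcohol instead of by halide displacement.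

Step 10. Sulfation may occur at the axial 3-hydroxyls or at all four hydroxyls, and the acidic ion exchange may damage the nonaene. Fallback, from 16 back to 18: trimethyl orthoacetate with pyridinium p-toluenesulfonate gives the bis(cyclic orthoacetate) F5. Dilute aqueous acetic acid should open each orthoester to the axial ester (the known kinetic preference for cis-diols on six-membered rings), giving the 3,3'-diacetate F6 with only the equatorial 4,4'-hydroxyls free. SO3·pyridine then sulfates these to the diacetate bis(hydrogen sulfate) F7, and K2CO3 in MeOH followed by the same cold cation exchange gives 18.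

**Further compounds**
F1 | step 2 | tert-butyldimethyl{[(2E,4E)-3-methyl-5-(4,4,5,5-tetramethyl-1,3,2-dioxaborolan-2-yl)penta-2,4-dien-1-yl]oxy}silane | CC(C)(C)[Si](C)(C)OC/C=C(C)/C=C/B1OC(C)(C)C(C)(C)O1
F2 | step 2 | (3S)-3-[(1E,3E)-5-(tert-butyldimethylsilyloxy)-3-methylpenta-1,3-dien-1-yl]-4,4-dimethylcyclopentan-1-one | O=C1C[C@@H](/C=C/C(C)=C/CO[Si](C)(C)C(C)(C)C)C(C)(C)C1
F3 | step 6 | {[(3R,4R)-4-[(1E,3E)-5-(tert-butyldimethylsilyloxy)-3-methylpenta-1,3-dien-1-yl]-3,5,5-trimethylcyclohex-1-en-1-yl]oxy}trimethylsilane | C[Si](C)(C)OC1=C[C@H](C)[C@@H](/C=C/C(C)=C/CO[Si](C)(C)C(C)(C)C)C(C)(C)C1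
F4 | step 6 | (2R,3R,4R)-4-[(1E,3E)-5-(tert-butyldimethylsilyloxy)-3-methylpenta-1,3-dien-1-yl]-2-hydroxy-3,5,5-trimethylcyclohexan-1-one (hydroxyl axial) | CC(C)(C)[Si](C)(C)OC/C=C(C)/C=C/[C@@H]1[C@@H](C)[C@@H](O)C(=O)CC1(C)C
F5 | step 10 | 3,4:3',4'-bis-O-(1-methoxyethylidene) derivative of 16 | CC(/C=C/C=C(C)/C=C/[C@@H]1[C@@H](C)[C@H](OC2(C)OC)[C@H](O2)CC1(C)C)=C\C=C\C=C(C)\C=C\C=C(C)\C=C\[C@@H]1[C@@H](C)[C@H](OC2(C)OC)[C@H](O2)CC1(C)C
F6 | step 10 | 3,3'-di-O-acetate of 16 | CC(/C=C/C=C(C)/C=C/[C@@H]1[C@@H](C)[C@H](O)[C@H](OC(C)=O)CC1(C)C)=C\C=C\C=C(C)\C=C\C=C(C)\C=C\[C@@H]1[C@@H](C)[C@H](O)[C@H](OC(C)=O)CC1(C)C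
F7 | step 10 | 3,3'-di-O-acetate of 18 | CC(/C=C/C=C(C)/C=C/[C@@H]1[C@@H](C)[C@H](OS(=O)(=O)O)[C@H](OC(C)=O)CC1(C)C)=C\C=C\C=C(C)\C=C\C=C(C)\C=C\[C@@H]1[C@@H](C)[C@H](OS(=O)(=O)O)[C@H](OC(C)=O)CC1(C)C
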